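**Strategy.** Everything rests on disconnecting C2–C3 of the ten-membered ring and tying C1 to C5 through one oxygen: both carbons carry oxygen in the target (the 1,10- and 4,5-epoxides), so they can sit in an oxocane (O, C1, C10, C9, C8, C7, C6, C5) whose exocyclic C1=C2 methylene and C5-bound (E)-alkoxypropenyl arm (C4=C3) make an allyl vinyl ether. One thermal Claisen shift forms C2–C3, breaks C5–O and gives the cyclodecenone with the C1 ketone, the Z C4=C5 olefin and the C3 ether stereocentre. The precursor is this 2-methyleneoxocane, carrying the 9,10-acetonide, the C8 silyl ether and the C7 isopropenyl group, made by methylenation of an eight-membered lactone.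

Key step: step 14

Assumption: germacrane numbering is used throughout (ring C1–C10, methyl on C4 and C10, isopropenyl on C7), and the compounds marked as starting materials are taken as purchasable.

## Route

Step 1
Reactants: 1 (5S)-5-(hydroxymethyl)oxolan-2-one
Product: 2 (2S)-5-oxooxolane-2-carbaldehyde
Conditions: 2,2,6,6-tetramethylpiperidin-1-oxyl (cat.), PhI(OAc)2, CH2Cl2, rt
Reagents that add atoms: none
Why: Nitroxyl-catalysed alcohol oxidation should stop at the aldehyde under anhydrous, base-free conditions, so the C8 stereocentre next to the new carbonyl is not epimerized.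

Step 2
Reactants: 2 lactone aldehyde; 3 ethyl 2-[bis(2,2,2-trifluoroethoxy)phosphoryl]propanoate
Product: 4 Z-enoate lactone
Conditions: KN(SiMe3)2, 18-crown-6, THF, −78 °C
Reagents that add atoms: none
Why: Still–Gennari olefination should give the Z trisubstituted enoate (ester cis to C8), the geometry whose syn-dihydroxylation leads to the 9,10 relative configuration of the target.

Step 3
Reactants: 4 Z-enoate lactone
Product: 5 9,10-diol lactone
Conditions: K2OsO2(OH)4 (cat.), N-methylmorpholine N-oxide, acetone/H2O, 0 °C → rt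
Reagents that add atoms: N-methylmorpholine N-oxide, C[N+]1([O-])CCOCC1; water, O
Why: Upjohn dihydroxylation adds both oxygens syn, which fixes C9 against C10, and allylic 1,3-strain of the Z-enoate holds C8–H in the alkene plane so that osmium should add anti to the C8–O bond and give the 8,9-anti (9S,10S) diol, the enoate being the only alkene present at this stage.

Step 4
Reactants: 5 9,10-diol lactone
Product: 6 acetonide lactone
Conditions: 2,2-dimethoxypropane, camphorsulfonic acid (cat.), CH2Cl2, rt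
Reagents that add atoms: 2,2-dimethoxypropane, COC(C)(C)OC
Why: Acid-catalysed acetalization ties the secondary C9 and tertiary C10 hydroxyls into a dioxolane that later eases ester hydrolysis and preorganizes the chain for ring closure.

Step 5
Reactants: 6 acetonide lactone
Product: 8 butenolide, via selanyl lactone 7 (not isolated)
Conditions: LiN(i-Pr)2, THF, −78 °C; PhSeBr; then 30% H2O2, pyridine, CH2Cl2, 0 °C → rt
Reagents that add atoms: none
Why: Selenenylation of the lactone enolate (the only enolizable carbonyl, because C10 is quaternary) followed by selenoxide syn-elimination should give the conjugated butenolide without touching C8.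

Step 6
Reactants: 8 butenolide; 9 prop-1-en-2-ylmagnesium bromide
Product: 10 trans-isopropenyl lactone
Conditions: CuBr·SMe2 (cat.), Me3SiCl, THF, −78 °C
Reagents that add atoms: none
Why: Copper-catalysed conjugate addition to a γ-substituted butenolide should deliver the isopropenyl group anti to the C8 side chain, which sets C7 (R) trans to C8.

Step 7
Reactants: 10 trans-isopropenyl lactone
Product: 12 silyl ether Weinreb amide, via hydroxy amide 11 (not isolated)
Conditions: MeNH(OMe)·HCl, AlMe3, CH2Cl2, 0 °C → rt; then 2,6-lutidine, t-BuMe2SiOTf, −20 → 0 °C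
Reagents that add atoms: N,O-dimethylhydroxylamine hydrochloride, CNOC.Cl; tert-butyldimethylsilyl trifluoromethanesulfonate, CC(C)(C)[Si](C)(C)OS(=O)(=O)C(F)(F)F
Why: Aluminium-amide aminolysis (Weinreb amide formation) should open the γ-lactone in preference to the hindered α-quaternary ethyl ester, and silylation of the aluminium alkoxide in the same flask prevents relactonization.

Step 8
Reactants: 12 silyl ether Weinreb amide
Product: 13 C5 aldehyde
Conditions: i-Bu2AlH, THF, −78 °C
Reagents that add atoms: none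
Why: Hydride reduction of the Weinreb amide stops at the aldehyde through the chelated tetrahedral intermediate, while the neopentyl-type ethyl ester reacts more slowly at this temperature.

Step 9
Reactants: 14 (4-methoxyphenyl)methanol; 15 trichloroethene
Product: 18 4-methoxybenzyl prop-1-ynyl ether, via dichlorovinyl ether 16 (not isolated), via lithium alkoxyacetylide 17 (not isolated)
Conditions: KH, THF, 0 °C; 15, −50 °C → rt; n-BuLi, −78 → −40 °C; MeI, DMPU, −78 → 0 °C; kept cold and used at once
Reagents that add atoms: iodomethane, CI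
Why: Addition–elimination of the alkoxide on trichloroethene gives the dichlorovinyl ether, which n-BuLi converts by elimination and chlorine–lithium exchange into the lithium alkoxyacetylide that is methylated at carbon (alkynyl ether synthesis).

Step 10
Reactants: 13 C5 aldehyde; 18 4-methoxybenzyl prop-1-ynyl ether
Product: 21 allylic alcohol ester, via alkenylborane 19 (not isolated), via alkenylzinc 20 (not isolated)
Conditions: 18, Cy2BH (from BH3·SMe2 and cyclohexene), toluene, 0 °C; Et2Zn, −78 °C; (−)-3-exo-morpholinoisoborneol (5 mol %), then 13, −10 °C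
Reagents that add atoms: none
Why: Syn-hydroboration puts boron on the methyl-bearing carbon trans to oxygen, boron–zinc exchange keeps this geometry, and the amino-alcohol-catalysed asymmetric alkenylzinc addition should take place on the Si face of the aldehyde under catalyst control to set C5 (R), the remote C7 centre exerting little bias and the zinc reagent leaving the ester untouched.

Step 11
Reactants: 21 allylic alcohol ester
Product: 22 seco acid
Conditions: LiOH·H2O, THF/MeOH/H2O, rt; AcOH to pH 6, 0 °C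
Reagents that add atoms: lithium hydroxide, [Li+].[OH-]
Why: Saponification of the ethyl ester, activated by the α-alkoxy oxygen of the dioxolane, should proceed at rt, and the work-up is kept near neutral because the γ-hydroxy enol ether ionizes under acid.

Step 12
Reactants: 22 seco acid
Product: 23 eight-membered lactone
Conditions: 2-methyl-6-nitrobenzoic anhydride, 4-(dimethylamino)pyridine, CH2Cl2 (1 mM, slow addition), rt
Reagents that add atoms: none
Why: Shiina macrolactonization activates the acid as a mixed anhydride under high dilution at rt, the cis-fused dioxolane and the ring substituents lowering the conformational cost of the eight-membered ring, and C5 reacts with retention.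

Step 13
Reactants: 23 eight-membered lactone
Product: 24 2-methyleneoxocane
Conditions: Cp2Ti(μ-Cl)(μ-CH2)AlMe2, pyridine, THF/toluene, −40 → 0 °C; aq. NaOH
Reagents that add atoms: Cp2Ti(μ-Cl)(μ-CH2)AlMe2, C[Al-]1(C)C[Ti](C2C=CC=C2)(C2C=CC=C2)[Cl+]1
Why: Tebbe methylenation with the chloride-bridged titanium–aluminium methylidene converts the lactone carbonyl into the exocyclic enol ether (C2) at low temperature, so the allyl vinyl ether does not rearrange while a titanium carbene that would methylenate the resulting ketone is still present.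

Step 14
Reactants: 24 2-methyleneoxocane
Product: 25 (4Z)-cyclodecenone
Conditions: toluene (degassed), 2,6-di-tert-butyl-4-methylphenol (cat.), base-washed sealed tube, 130 °C
Reagents that add atoms: none
Why: On heating, the allyl vinyl ether C2=C1–O–C5–C4=C3 held in the oxocane undergoes a concerted, suprafacial [3,3] shift through a chair-like bicyclic transition state in which C2 bonds to C3 while the C5–O bond breaks and the C1 carbonyl forms. The closest known reaction type is the Claisen ring expansion of 2-methylene-6-vinyltetrahydropyrans to cyclooct-4-enones, run here on the larger cyclic ether, and the alkoxy donor on C3 at the allyl terminus is expected to lower the barrier. The ten-membered carbocycle is closed by a two-atom ring expansion of the eight-membered ether and not by an end-to-end cyclization, so the entropic cost of a medium-ring closure is not paid in this step. The new C3 stereocentre is controlled by the C5 configuration (R) and the E enol ether geometry: bonding occurs on the face of the allyl unit from which the ring oxygen leaves, which gives 3S when the olefin formed is Z. The step needs Z over E selectivity at C4=C5, secured by the five-carbon tether C6–C10, which can span C1 and C5 only with C6 axial on the chair; acid-free, neutral conditions guard against ionization of the allylic C5–O bond.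

Step 15
Reactants: 25 (4Z)-cyclodecenone
Product: 26 (1S)-alcohol
Conditions: (R)-1-methyl-3,3-diphenyltetrahydro-1H,3H-pyrrolo[1,2-c][1,3,2]oxazaborole (0.3 equiv), catecholborane, toluene, −78 → −40 °C
Reagents that add atoms: none
Why: Corey–Bakshi–Shibata reduction under reagent control (large group the quaternary C10, small group C2H2) should give the (1S)-alcohol needed for epoxide closure with inversion, catecholborane being too unreactive to hydroborate the alkenes at this temperature.

Step 16
Reactants: 26 (1S)-alcohol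
Product: 27 C1 mesylate
Conditions: MsCl, Et3N, CH2Cl2, 0 °C
Reagents that add atoms: methanesulfonyl chloride, CS(=O)(=O)Cl
Why: Sulfonylation of the only free hydroxyl through the sulfene pathway tolerates the hindered position next to the quaternary C10.

Step 17
Reactants: 27 C1 mesylate
Product: 28 C8 alcohol
Conditions: HF·pyridine, pyridine, THF, 0 °C → rt
Reagents that add atoms: none
Why: Buffered fluoride cleavage of the secondary silyl ether leaves the acetonide, the PMB ether and the mesylate intact.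

Step 18
Reactants: 28 C8 alcohol; 29 3-methylbut-2-enoyl chloride
Product: 30 C8 senecioate
Conditions: pyridine, 4-(dimethylamino)pyridine (cat.), CH2Cl2, 0 °C → rt
Reagents that add atoms: none
Why: Acylation of the only free hydroxyl installs the senecioate while C9–O is still tied in the acetonide, so no choice between the C8 and C9 hydroxyls is ever needed and no free hydroxyl homoallylic to the isopropenyl group remains to misdirect the later epoxidation.

Step 19
Reactants: 30 C8 senecioate
Product: 31 9,10-diol mesylate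
Conditions: TsOH·H2O (cat.), MeOH, rt
Reagents that add atoms: none
Why: Acid-catalysed transacetalization to methanol removes the isopropylidene group before any epoxide is present, under conditions the conjugated ester, the mesylate and the PMB ether should survive.

Step 20
Reactants: 31 9,10-diol mesylate
Product: 32 C9 triethylsilyl ether
Conditions: Et3SiCl, imidazole, DMF, 0 °C
Reagents that add atoms: chlorotriethylsilane, CC[Si](Cl)(CC)CC
Why: Silylation is selective for the secondary C9 hydroxyl over the tertiary C10 hydroxyl and blocks acyl migration from C8 in the basic step that follows.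

Step 21
Reactants: 32 C9 triethylsilyl ether
Product: 33 1,10-epoxide
Conditions: NaH, THF, 0 °C → rt
Reagents that add atoms: none
Why: Deprotonation of the tertiary C10 hydroxyl triggers an intramolecular Williamson displacement (3-exo-tet) of the mesylate with inversion at C1, which should give the 1,10-epoxide with the target configuration (C2 and C9 cis).

Step 22
Reactants: 33 1,10-epoxide
Product: 34 C3 allylic alcohol
Conditions: 2,3-dichloro-5,6-dicyano-1,4-benzoquinone, CH2Cl2/pH 7 phosphate buffer, 0 °C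
Reagents that add atoms: none
Why: Oxidative cleavage of the PMB ether by hydride abstraction at its benzylic carbon under buffered conditions spares the epoxide, the silyl ether, the ester and the isolated alkenes.

Step 23
Reactants: 34 C3 allylic alcohol
Product: 35 bis-epoxy alcohol
Conditions: 3-chloroperoxybenzoic acid (1.05 equiv), NaHCO3, CH2Cl2, −20 → 0 °C
Reagents that add atoms: 3-chloroperoxybenzoic acid, O=C(OO)c1cccc(Cl)c1
Why: Prilezhaev epoxidation guided by hydrogen bonding to the C3 hydroxyl should take the trisubstituted ring alkene, which is more electron-rich than the isopropenyl and the conjugated senecioate alkenes, on its outer face in the conformer that minimizes allylic 1,3-strain, giving the trans (threo) epoxy alcohol that peracids give with Z-allylic alcohols both in medium rings and in open chains, which is the 4,5-epoxide configuration of the target.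

Step 24
Reactants: 35 bis-epoxy alcohol; 36 (2Z)-2-methylbut-2-enoic acid
Product: 37 C3 angelate
Conditions: 36, 2,4,6-trichlorobenzoyl chloride, Et3N, THF, rt, filtered; then 35, toluene, 60 °C
Reagents that add atoms: none
Why: Yamaguchi esterification through the mixed anhydride, run without a nucleophilic catalyst, acylates the only free hydroxyl and avoids the Z to E isomerization to the tiglate.

Step 25
Reactants: 37 C3 angelate
Product: 38 CNP0320216.1
Conditions: HF·pyridine, pyridine, THF, 0 °C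
Reagents that add atoms: none
Why: Buffered fluoride desilylation frees C9–OH under non-basic conditions, so the neighbouring C8 ester should not migrate and both epoxides should survive.

## Compound list

1 | (5S)-5-(hydroxymethyl)oxolan-2-one | OC[C@H]1OC(=O)CC1 | starting material
2 | (2S)-5-oxooxolane-2-carbaldehyde | O=C[C@H]1OC(=O)CC1 | intermediate
3 | ethyl 2-[bis(2,2,2-trifluoroethoxy)phosphoryl]propanoate | CCOC(=O)C(C)P(=O)(OCC(F)(F)F)OCC(F)(F)F | starting material
4 | ethyl (2Z)-2-methyl-3-[(2S)-5-oxooxolan-2-yl]prop-2-enoate | CCOC(=O)/C(C)=C\[C@H]1OC(=O)CC1 | intermediate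
5 | ethyl (2S,3S)-2,3-dihydroxy-2-methyl-3-[(2S)-5-oxooxolan-2-yl]propanoate | CCOC(=O)[C@@](C)(O)[C@@H](O)[C@H]1OC(=O)CC1 | intermediate
6 | ethyl (4S,5S)-2,2,4-trimethyl-5-[(2S)-5-oxooxolan-2-yl]-1,3-dioxolane-4-carboxylate | CCOC(=O)[C@@]1(C)OC(C)(C)O[C@H]1[C@H]1OC(=O)CC1 | intermediate
7 | ethyl (4S,5S)-2,2,4-trimethyl-5-[(2S)-5-oxo-4-(phenylselanyl)oxolan-2-yl]-1,3-dioxolane-4-carboxylate (both epimers at the selenium-bearing carbon) | CCOC(=O)[C@@]1(C)OC(C)(C)O[C@H]1[C@H]1OC(=O)C([Se]c2ccccc2)C1 | intermediate (not isolated)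
8 | ethyl (4S,5S)-2,2,4-trimethyl-5-[(2S)-5-oxo-2,5-dihydrofuran-2-yl]-1,3-dioxolane-4-carboxylate | CCOC(=O)[C@@]1(C)OC(C)(C)O[C@H]1[C@H]1OC(=O)C=C1 | intermediate
9 | prop-1-en-2-ylmagnesium bromide | CC(=C)[Mg]Br | starting material
10 | ethyl (4S,5S)-2,2,4-trimethyl-5-[(2S,3R)-5-oxo-3-(prop-1-en-2-yl)oxolan-2-yl]-1,3-dioxolane-4-carboxylate | CCOC(=O)[C@@]1(C)OC(C)(C)O[C@H]1[C@H]1OC(=O)C[C@@H]1C(C)=C | intermediate
11 | ethyl (4S,5S)-5-[(1S,2R)-1-hydroxy-4-[methoxy(methyl)amino]-4-oxo-2-(prop-1-en-2-yl)butyl]-2,2,4-trimethyl-1,3-dioxolane-4-carboxylate (present as its aluminium alkoxide) | CCOC(=O)[C@@]1(C)OC(C)(C)O[C@H]1[C@@H](O)[C@@H](C(C)=C)CC(=O)N(C)OC | intermediate (not isolated)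
12 | ethyl (4S,5S)-5-[(1S,2R)-1-[(tert-butyldimethylsilyl)oxy]-4-[methoxy(methyl)amino]-4-oxo-2-(prop-1-en-2-yl)butyl]-2,2,4-trimethyl-1,3-dioxolane-4-carboxylate | CCOC(=O)[C@@]1(C)OC(C)(C)O[C@H]1[C@@H](O[Si](C)(C)C(C)(C)C)[C@@H](C(C)=C)CC(=O)N(C)OC | intermediate
13 | ethyl (4S,5S)-5-[(1S,2R)-1-[(tert-butyldimethylsilyl)oxy]-4-oxo-2-(prop-1-en-2-yl)butyl]-2,2,4-trimethyl-1,3-dioxolane-4-carboxylate | CCOC(=O)[C@@]1(C)OC(C)(C)O[C@H]1[C@@H](O[Si](C)(C)C(C)(C)C)[C@@H](C(C)=C)CC=O | intermediate
14 | (4-methoxyphenyl)methanol | COc1ccc(CO)cc1 | starting material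
15 | trichloroethene | ClC=C(Cl)Cl | starting material
16 | 1-({[(E)-1,2-dichloroethenyl]oxy}methyl)-4-methoxybenzene | COc1ccc(CO/C(Cl)=C\Cl)cc1 | intermediate (not isolated)
17 | lithium 2-[(4-methoxybenzyl)oxy]ethynide | [Li]C#COCc1ccc(OC)cc1 | intermediate (not isolated)
18 | 1-methoxy-4-[(prop-1-yn-1-yloxy)methyl]benzene | CC#COCc1ccc(OC)cc1 | intermediate
19 | dicyclohexyl{(1Z)-1-[(4-methoxybenzyl)oxy]prop-1-en-2-yl}borane (boron trans to oxygen) | COc1ccc(CO/C=C(\C)B(C2CCCCC2)C2CCCCC2)cc1 | intermediate (not isolated)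
20 | ethyl{(1E)-1-[(4-methoxybenzyl)oxy]prop-1-en-2-yl}zinc (zinc trans to oxygen) | CC[Zn]/C(C)=C/OCc1ccc(OC)cc1 | intermediate (not isolated)
21 | ethyl (4S,5S)-5-[(1S,2R,4R,5E)-1-[(tert-butyldimethylsilyl)oxy]-4-hydroxy-6-[(4-methoxybenzyl)oxy]-5-methyl-2-(prop-1-en-2-yl)hex-5-en-1-yl]-2,2,4-trimethyl-1,3-dioxolane-4-carboxylate | CCOC(=O)[C@@]1(C)OC(C)(C)O[C@H]1[C@@H](O[Si](C)(C)C(C)(C)C)[C@@H](C(C)=C)C[C@@H](O)/C(C)=C/OCc1ccc(OC)cc1 | intermediate
22 | (4S,5S)-5-[(1S,2R,4R,5E)-1-[(tert-butyldimethylsilyl)oxy]-4-hydroxy-6-[(4-methoxybenzyl)oxy]-5-methyl-2-(prop-1-en-2-yl)hex-5-en-1-yl]-2,2,4-trimethyl-1,3-dioxolane-4-carboxylic acid | OC(=O)[C@@]1(C)OC(C)(C)O[C@H]1[C@@H](O[Si](C)(C)C(C)(C)C)[C@@H](C(C)=C)C[C@@H](O)/C(C)=C/OCc1ccc(OC)cc1 | intermediate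
23 | eight-membered lactone (oxocan-2-one: O, C1, C10, C9, C8, C7, C6, C5) with 9,10-acetonide, 10-methyl, 8-OTBS, 7-isopropenyl and 5-[(E)-2-(4-methoxybenzyloxy)-1-methylvinyl]; (5R,7R,8S,9S,10S) | C=C(C)[C@H]1C[C@H](/C(C)=C/OCc2ccc(OC)cc2)OC(=O)[C@@]3(C)OC(C)(C)O[C@H]3[C@H]1O[Si](C)(C)C(C)(C)C | intermediate
24 | 2-methylene-8-[(E)-2-(4-methoxybenzyloxy)-1-methylvinyl]oxocane with 9,10-acetonide, 10-methyl, 8-OTBS and 7-isopropenyl; (5R,7R,8S,9S,10S) | C=C(C)[C@H]1C[C@H](/C(C)=C/OCc2ccc(OC)cc2)OC(=C)[C@@]3(C)OC(C)(C)O[C@H]3[C@H]1O[Si](C)(C)C(C)(C)C | intermediate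
25 | (3S,4Z,7R,8S,9S,10S)-8-[(tert-butyldimethylsilyl)oxy]-9,10-(isopropylidenedioxy)-3-[(4-methoxybenzyl)oxy]germacra-4,11-dien-1-one | C=C(C)[C@H]1C/C=C(C)\[C@@H](OCc2ccc(OC)cc2)CC(=O)[C@@]3(C)OC(C)(C)O[C@H]3[C@H]1O[Si](C)(C)C(C)(C)C | intermediate
26 | (1S,3S,4Z,7R,8S,9S,10R)-8-[(tert-butyldimethylsilyl)oxy]-9,10-(isopropylidenedioxy)-3-[(4-methoxybenzyl)oxy]germacra-4,11-dien-1-ol | C=C(C)[C@H]1C/C=C(C)\[C@@H](OCc2ccc(OC)cc2)C[C@H](O)[C@@]3(C)OC(C)(C)O[C@H]3[C@H]1O[Si](C)(C)C(C)(C)C | intermediate
27 | methanesulfonate of 26 at C1; (1S,3S,4Z,7R,8S,9S,10S) | C=C(C)[C@H]1C/C=C(C)\[C@@H](OCc2ccc(OC)cc2)C[C@H](OS(C)(=O)=O)[C@@]3(C)OC(C)(C)O[C@H]3[C@H]1O[Si](C)(C)C(C)(C)C | intermediate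
28 | (1S,3S,4Z,7R,8S,9S,10S)-8-hydroxy-9,10-(isopropylidenedioxy)-3-[(4-methoxybenzyl)oxy]germacra-4,11-dien-1-yl methanesulfonate | C=C(C)[C@H]1C/C=C(C)\[C@@H](OCc2ccc(OC)cc2)C[C@H](OS(C)(=O)=O)[C@@]3(C)OC(C)(C)O[C@H]3[C@H]1O | intermediate
29 | 3-methylbut-2-enoyl chloride | CC(C)=CC(=O)Cl | starting material
30 | 3-methylbut-2-enoate of 28 at C8; (1S,3S,4Z,7R,8S,9S,10S) | C=C(C)[C@H]1C/C=C(C)\[C@@H](OCc2ccc(OC)cc2)C[C@H](OS(C)(=O)=O)[C@@]3(C)OC(C)(C)O[C@H]3[C@H]1OC(=O)C=C(C)C | intermediate
31 | (1S,3S,4Z,7R,8S,9S,10S)-9,10-dihydroxy-1-(methanesulfonyloxy)-3-[(4-methoxybenzyl)oxy]germacra-4,11-dien-8-yl 3-methylbut-2-enoate | C=C(C)[C@H]1C/C=C(C)\[C@@H](OCc2ccc(OC)cc2)C[C@H](OS(C)(=O)=O)[C@@](C)(O)[C@@H](O)[C@H]1OC(=O)C=C(C)C | intermediate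
32 | 9-O-triethylsilyl ether of 31; (1S,3S,4Z,7R,8S,9S,10S) | C=C(C)[C@H]1C/C=C(C)\[C@@H](OCc2ccc(OC)cc2)C[C@H](OS(C)(=O)=O)[C@@](C)(O)[C@@H](O[Si](CC)(CC)CC)[C@H]1OC(=O)C=C(C)C | intermediate
33 | (1R,3S,4Z,7R,8S,9S,10R)-1,10-epoxy-3-[(4-methoxybenzyl)oxy]-9-[(triethylsilyl)oxy]germacra-4,11-dien-8-yl 3-methylbut-2-enoate | C=C(C)[C@H]1C/C=C(C)\[C@@H](OCc2ccc(OC)cc2)C[C@H]2O[C@@]2(C)[C@@H](O[Si](CC)(CC)CC)[C@H]1OC(=O)C=C(C)C | intermediate
34 | (1R,3S,4Z,7R,8S,9S,10R)-1,10-epoxy-3-hydroxy-9-[(triethylsilyl)oxy]germacra-4,11-dien-8-yl 3-methylbut-2-enoate | C=C(C)[C@H]1C/C=C(C)\[C@@H](O)C[C@H]2O[C@@]2(C)[C@@H](O[Si](CC)(CC)CC)[C@H]1OC(=O)C=C(C)C | intermediate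
35 | (1R,3S,4R,5S,7R,8S,9S,10R)-1,10:4,5-diepoxy-3-hydroxy-9-[(triethylsilyl)oxy]germacr-11-en-8-yl 3-methylbut-2-enoate | C=C(C)[C@H]1C[C@@H]2O[C@]2(C)[C@@H](O)C[C@H]2O[C@@]2(C)[C@@H](O[Si](CC)(CC)CC)[C@H]1OC(=O)C=C(C)C | intermediate
36 | (2Z)-2-methylbut-2-enoic acid (angelic acid) | C/C=C(/C)C(=O)O | starting material
37 | (1R,3S,4S,5S,7R,8S,9S,10R)-1,10:4,5-diepoxy-3-{[(2Z)-2-methylbut-2-enoyl]oxy}-9-[(triethylsilyl)oxy]germacr-11-en-8-yl 3-methylbut-2-enoate | C=C(C)[C@H]1C[C@@H]2O[C@]2(C)[C@@H](OC(=O)/C(C)=C\C)C[C@H]2O[C@@]2(C)[C@@H](O[Si](CC)(CC)CC)[C@H]1OC(=O)C=C(C)C | intermediate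
38 | CNP0320216.1: (1R,3S,4S,5S,7R,8S,9S,10S)-1,10:4,5-diepoxy-9-hydroxy-3-{[(2Z)-2-methylbut-2-enoyl]oxy}germacr-11-en-8-yl 3-methylbut-2-enoate | C=C(C)[C@H]1C[C@@H]2O[C@]2(C)[C@@H](OC(=O)/C(C)=C\C)C[C@H]2O[C@@]2(C)[C@@H](O)[C@H]1OC(=O)C=C(C)C | target

## Step count and risks

Total step count: 25. Longest linear sequence: 24 steps (steps 1–8 and 10–25; step 9 makes the side reagent 18).

The three steps most likely to fail:

**Step 14 (Claisen ring expansion).** The rearrangement may stall, or the allylic C5–O bond may ionize so that the material eliminates or recombines through the conformer with C6 equatorial, which would give the E olefin and the C3 epimer. The fallback closes the ring at C3–C4 instead; it sets out from aldehyde 13 and returns at ketone 25. Stork–Zhao olefination of 13 with (1-iodoethyl)triphenylphosphonium iodide and NaN(SiMe3)2 should give the Z vinyl iodide ester F1. Reduction with i-Bu2AlH at −78 °C should give the C1 aldehyde F2, and addition of lithiated ethyl acetate the β-hydroxy ester F3 (both C1 epimers are usable, since C1 is oxidized later). Et3SiOTf/2,6-lutidine gives the silyl ether F4 and i-Bu2AlH the C3 aldehyde F5. Nozaki–Hiyama–Kishi cyclization (CrCl2, NiCl2 cat., DMSO/THF, high dilution) should give the ten-membered allylic alcohol F6 with the Z olefin kept; the 3S epimer is taken on. 4-Methoxybenzyl trichloroacetimidate with La(OTf)3 (cat.) gives the PMB ether F7, pyridinium p-toluenesulfonate in MeOH removes the triethylsilyl group to give the C1 alcohol F8, and Dess–Martin periodinane then gives 25.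

**Step 12 (eight-membered lactonization).** Intermolecular esterification to dimers and oligomers may outrun closure of the strained ring, or the activated mixture may ionize the allylic alcohol. The fallback activates the alcohol instead of the acid; it sets out from aldehyde 13 and returns at lactone 23. Step 10 run with (+)-3-exo-morpholinoisoborneol should give the C5-epimeric hydroxy ester F9, and LiOH the (5S) seco acid F10. Mitsunobu lactonization (PPh3, diisopropyl azodicarboxylate, toluene, high dilution) then closes the ring by carboxylate attack at C5 with inversion and gives 23.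

**Step 10 (asymmetric alkenylzinc addition).** The alkynyl ether or the alkenylmetal reagents may decompose before addition, or facial selectivity at C5 may be poor. The fallback builds the enol ether after a catalyst-controlled ketone reduction; it sets out from Weinreb amide 12 and returns at alcohol 21. Ethynylmagnesium bromide should convert 12 into the ynone F11, and Noyori transfer hydrogenation with RuCl[(R,R)-TsDPEN](p-cymene) in i-PrOH should give the (R)-propargylic alcohol F12. Negishi carboalumination (AlMe3, Cp2ZrCl2 cat.) followed by I2 gives the E vinyl iodide F13. Coupling with (4-methoxyphenyl)methanol 14 (CuI, 3,4,7,8-tetramethyl-1,10-phenanthroline, Cs2CO3, toluene, 80 °C) replaces iodine by the PMB-oxy group with retention and gives 21.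

Further compounds
F1 | step 14 | ethyl ester 13 with the aldehyde converted into a (Z)-2-iodoprop-1-enyl group (C5=C4, iodine cis to C6) | CCOC(=O)[C@@]1(C)OC(C)(C)O[C@H]1[C@@H](O[Si](C)(C)C(C)(C)C)[C@@H](C(C)=C)C/C=C(/C)I
F2 | step 14 | C1 aldehyde derived from F1 | O=C[C@@]1(C)OC(C)(C)O[C@H]1[C@@H](O[Si](C)(C)C(C)(C)C)[C@@H](C(C)=C)C/C=C(/C)I
F3 | step 14 | β-hydroxy ethyl ester from F2 and ethyl acetate (C1 epimers) | CCOC(=O)CC(O)[C@@]1(C)OC(C)(C)O[C@H]1[C@@H](O[Si](C)(C)C(C)(C)C)[C@@H](C(C)=C)C/C=C(/C)I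
F4 | step 14 | C1 triethylsilyl ether of F3 | CCOC(=O)CC(O[Si](CC)(CC)CC)[C@@]1(C)OC(C)(C)O[C@H]1[C@@H](O[Si](C)(C)C(C)(C)C)[C@@H](C(C)=C)C/C=C(/C)I
F5 | step 14 | C3 aldehyde derived from F4 | O=CCC(O[Si](CC)(CC)CC)[C@@]1(C)OC(C)(C)O[C@H]1[C@@H](O[Si](C)(C)C(C)(C)C)[C@@H](C(C)=C)C/C=C(/C)I
F6 | step 14 | ten-membered (3S,4Z) allylic alcohol with C1 triethylsilyl ether, 9,10-acetonide and C8 TBS ether | C=C(C)[C@H]1C/C=C(C)\[C@@H](O)CC(O[Si](CC)(CC)CC)[C@@]3(C)OC(C)(C)O[C@H]3[C@H]1O[Si](C)(C)C(C)(C)C
F7 | step 14 | C3 4-methoxybenzyl ether of F6 | C=C(C)[C@H]1C/C=C(C)\[C@@H](OCc2ccc(OC)cc2)CC(O[Si](CC)(CC)CC)[C@@]3(C)OC(C)(C)O[C@H]3[C@H]1O[Si](C)(C)C(C)(C)C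
F8 | step 14 | C1 alcohol from F7 (C1 epimers) | C=C(C)[C@H]1C/C=C(C)\[C@@H](OCc2ccc(OC)cc2)CC(O)[C@@]3(C)OC(C)(C)O[C@H]3[C@H]1O[Si](C)(C)C(C)(C)C
F9 | step 12 | C5 epimer (5S) of hydroxy ester 21 | CCOC(=O)[C@@]1(C)OC(C)(C)O[C@H]1[C@@H](O[Si](C)(C)C(C)(C)C)[C@@H](C(C)=C)C[C@H](O)/C(C)=C/OCc1ccc(OC)cc1
F10 | step 12 | C5 epimer (5S) of seco acid 22 | OC(=O)[C@@]1(C)OC(C)(C)O[C@H]1[C@@H](O[Si](C)(C)C(C)(C)C)[C@@H](C(C)=C)C[C@H](O)/C(C)=C/OCc1ccc(OC)cc1
F11 | step 10 | ethynyl ketone at C5 derived from 12 | CCOC(=O)[C@@]1(C)OC(C)(C)O[C@H]1[C@@H](O[Si](C)(C)C(C)(C)C)[C@@H](C(C)=C)CC(=O)C#C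
F12 | step 10 | (5R)-propargylic alcohol derived from F11 | CCOC(=O)[C@@]1(C)OC(C)(C)O[C@H]1[C@@H](O[Si](C)(C)C(C)(C)C)[C@@H](C(C)=C)C[C@@H](O)C#C
F13 | step 10 | (5R)-allylic alcohol with (E)-2-iodo-1-methylvinyl group derived from F12 | CCOC(=O)[C@@]1(C)OC(C)(C)O[C@H]1[C@@H](O[Si](C)(C)C(C)(C)C)[C@@H](C(C)=C)C[C@@H](O)/C(C)=C/I
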